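**Convention and assumption.** Cembrane numbering is used throughout: ring carbons C1–C14 (C1 carries the acrylate unit), C15/C16/C17 the acrylate α-carbon, carbonyl and methylene, C18–C20 the methyls on C4, C8 and C12. Read this way the target is 1S,4S,5R,13R,8Z,11E, and its O4/O5 pair is erythro, that is cis on the 14-membered ring.

## The problem

The target (33) is a cembranolide: a 14-membered carbocycle (C1–C14) bridged from C1 to C4 by an α-methylene ε-lactone (seven-membered ring C1–C2–C3–C4–O–C16–C15). The lactone oxygen therefore sits on a quaternary carbon, and its neighbour C5 carries a free secondary hydroxyl. There are four stereocentres. C4 and C5 are contiguous and can control each other. C1 is separated from C4 and from C13 by flexible methylene groups and cannot be trusted to control either. C1 is therefore best bought from the chiral pool, C13 set by a reagent, and C4/C5 handled together. The chain carries a skipped diene with one Z (C8) and one E (C12) trisubstituted alkene, and both geometries must be fixed before the ring closes. The fragile groups are: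

- the α-methylene lactone, a Michael and radical acceptor, which must come last;
- the secondary allylic acetate at C13, which ionises under acid, reacts with zerovalent palladium and is base-labile;
- the doubly allylic C10 methylene, which can slide into conjugation whenever C13 is a ketone;
- the O4-acyl/O5-hydroxy pair, which is open to acyl shift.

The feature that makes the key step possible is the vicinal oxygenation at C4 (methyl-bearing, quaternary) and C5 (secondary): this is the retron of a reductive coupling of a C4 methyl ketone with a C5 aldehyde. A methyl ketone three carbons from C1, with an isopropenyl branch on C1, is exactly what ring-opened limonene provides. One caution shapes the plan: pinacol closures of rings this large do not reliably give the cis diol, so the route must not depend on the ring closure for C5.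

## Retrosynthesis

**Lactone C16–O4.** The target 33 is opened at the ester bond to the dihydroxy acid 31. Making the α-methylene lactone last keeps an acrylate away from every reducing metal used earlier. 31 is traced through enal 30 and triol 29 to the silyl ether 28, which are pure oxidation-state changes at C16. The forward reaction must acylate the tertiary O4 (seven-membered ring) in the presence of the secondary O5 (eight-membered ring).

**C5 configuration.** The cis diol 28 is traced to the α-hydroxy ketone 27, and 27 to the diol 26 of either C5 configuration. Compared with demanding a cis-selective ring closure, this moves C5 to a chelation-controlled reduction next to the tertiary hydroxyl. The ring closure is then asked only for the ring and for C4.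

**C4–C5 (key cut).** Diol 26 is cut between the two carbinol carbons to the open-chain keto aldehyde 24. Neighbouring ring cuts (C12–C13, C2–C3) would leave the quaternary C4 carbinol and its neighbour to be built in open-chain mode. The C4–C5 cut removes the ring and both carbinols at once and leaves two ordinary carbonyl termini that are easily masked as dimethyl acetals. 24 has only two stereocentres (C1, C13). The forward step needs high dilution, reduction of the two carbonyls only, and a useful preference for one face of the C4 ketone.

**C13 adjustments.** 24 comes from the bis-acetal acetate 23, the alcohol 22, the enone 21, the enedione 20 and the epimeric alcohols 19. C13 is set by a catalyst-controlled enone reduction on the open chain, where its sense is predictable. The C4 ketone is masked as its dimethyl ketal only for that reduction, and the acetate is installed before the ring closes so that O13 never has to be told apart from O5.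

**C12–C13.** Alcohol 19 is cut into aldehyde 6 (fragment A, C13–C4 plus C15–C18) and alkenyl iodide 18 (fragment B, C5–C12). Against a cut at C10–C11 or C13–C14, this one divides the chain into a half that is ring-opened limonene and a half that is nerol plus propyne. The chromium-mediated union attacks the aldehyde and ignores the methyl ketone, and the geometry of the alkenyl iodide is retained.

**Fragment A.** Aldehyde 6 comes from the silyl ether 5, the allylic alcohol 4 and the keto acetal 3, which is (S)-limonene (1) cleaved at its ring alkene. The limonene stereocentre becomes C1 with the correct S configuration, the ring methyl becomes C18, and allylic oxidation of the isopropenyl methyl supplies C16. A tert-butyldiphenylsilyl ether is chosen for O16 because two acetal hydrolyses lie ahead.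

**Fragment B.** Iodide 18 comes from the enyne 16 by syn hydrometalation. 16 is cut at C10–C11 into allylic bromide 13 and propyne (14). 13 goes back through alcohol 11 and acetal acetate 10 to neryl acetate 8 and nerol (7), whose Z alkene becomes C8=C9 and whose distal alkene is cleaved to the C5 aldehyde oxidation level.

## Roads not taken

**Alternative 1:** build the skipped diene by carbocupration and vinyl-oxirane opening. The cuts are C7–C8 and C9–C10. The alkylcopper made from Grignard reagent A3 adds syn across propyne (14) to give the Z-alkenylcopper A4, and its cuprate opens the vinyl oxirane A2 in the anti-SN2′ sense to give the open-chain dienol A1.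
- Merits: the Z alkene is made from propyne, independent of the isomeric purity of nerol. The C13 hydroxyl comes out with its configuration already set by the epoxide, so steps 12–14 of the chosen route would not be needed. The C5–C12 half is shorter.
- Weak points: A2 is a stereodefined epoxide with a vinyl group on a quaternary carbon and is itself several steps, including an asymmetric epoxidation, from the limonene half. The E geometry at C11=C12 depends on which conformer of a 2-methyl-2-vinyl oxirane reacts, and that preference is often modest. Direct SN2 opening competes. The chemistry is stoichiometric organocopper at low temperature.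
- Comparison: this road is at least as good as the chosen one for assembling the chain and better on step count around C13. It does not close the ring, and A1 would still need the same C4–C5 closure. The chosen plan sets against it commodity fragments with the Z alkene already in place, a catalytic-in-nickel union and a reduction whose sense is predictable.

**Alternative 2:** close the lactone last by carbonylation. The cuts are C15–C16 and C16–O4. Pd(PPh3)4 (zerovalent palladium) and CO turn the C15 alkenyl iodide A6 into an acylpalladium that the tertiary C4 hydroxyl captures, giving the bis-silyl lactone A5.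
- Merits: O5 is silylated, so the regiochemistry of lactone formation is beyond doubt, which is better than the unprotected lactonisation in step 23. One step replaces the oxidation sequence of steps 21–23.
- Weak points: a C15 iodide has to come from a C1 acetyl group, which places C1 α to a ketone (epimerisation risk) and raises a regiochemical question in the iodide synthesis. Capture of an acylpalladium by a tertiary alcohol to form a seven-membered ring is slow. An allylic acetate cannot be present with zerovalent palladium, so C13 must travel as a silyl ether and the acetate has to be placed at the very end, by selective C13 desilylation, acetylation and C5 desilylation on a Michael acceptor. This road is also silent on how the macrocycle is made.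
- Comparison: it wins on regiocontrol. The chosen plan offers a C1 centre that is never α to a carbonyl, an acetate in place from step 15, and no late carbonylation on the complete macrocycle.

**Alternative 3:** use carbon monoxide as C13 in a carbonylative Negishi ring closure. The cuts are C12–C13 and C13–C14. Zinc inserts into the primary C14 iodide of the lactone A8, and Pd(PPh3)4 under CO joins the alkylzinc to the C12 alkenyl iodide through an acylpalladium, giving the macrocyclic enone lactone A7.
- Merits: two C–C bonds and the 14-membered ring form in one step. C4 and C5 are set beforehand on the small lactone A8 by open-chain methods, which is clearly better than relying on the fold of a long chain for C4.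
- Weak points: the alkylzinc must be made beside an α-methylene lactone. Direct coupling without CO (a 13-membered ring) and β-hydride loss at C1–H compete with acyl transfer. Carbonylative closures of rings this size have little precedent. A7 still needs a C13 reduction on the macrocycle, with unknown facial bias and a reducible lactone nearby, followed by acetylation and desilylation.
- Comparison: it is better on C4/C5 control. The chosen plan sets against it a ring closure with direct precedent at this ring size, a C13 reduction done on the open chain, and a Michael acceptor that appears only in the last step.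

Key step: step 17

## Route

Step 1
Reactants: 1 (S)-(−)-limonene
Product: 3 (5S)-7,7-dimethoxy-5-(prop-1-en-2-yl)heptan-2-one, via methoxy hydroperoxide aldehyde 2 (not isolated)
Conditions: O3, CH2Cl2/MeOH, −78 °C; TsOH·H2O, rt; NaHCO3, then Me2S, rt
Reagents that add atoms: ozone, [O-][O+]=O; methanol, CO
Why: Ozonolysis by the Criegee mechanism with methanol trapping: the electron-rich trisubstituted ring alkene reacts before the isopropenyl group, the carbonyl oxide on the more substituted carbon is held as methoxy hydroperoxide 2 while acid acetalises the free aldehyde, and Me2S then reduces the hydroperoxide to the ketone; the limonene stereocentre (C1 of the target) is not involved.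

Step 2
Reactants: 3 (5S)-7,7-dimethoxy-5-(prop-1-en-2-yl)heptan-2-one
Product: 4 (5S)-5-(3-hydroxyprop-1-en-2-yl)-7,7-dimethoxyheptan-2-one
Conditions: SeO2 (cat.), t-BuOOH (anhydrous, decane), CH2Cl2, 0 °C to rt
Reagents that add atoms: tert-butyl hydroperoxide, CC(C)(C)OO (oxygen source, relayed by selenium dioxide, O=[Se]=O)
Why: Selenium dioxide allylic hydroxylation (ene reaction, then [2,3]-sigmatropic shift); on a 1,1-disubstituted alkene the methyl group is oxidised in preference to the methine, so the alkene stays in place and C1 keeps its configuration, while ketone and acetal are spectators under these mild conditions.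

Step 3
Reactants: 4 (5S)-5-(3-hydroxyprop-1-en-2-yl)-7,7-dimethoxyheptan-2-one
Product: 5 (5S)-5-{3-[(tert-butyldiphenylsilyl)oxy]prop-1-en-2-yl}-7,7-dimethoxyheptan-2-one
Conditions: TBDPSCl, imidazole, DMF, rt
Reagents that add atoms: tert-butyl(chloro)diphenylsilane, CC(C)(C)[Si](Cl)(c1ccccc1)c1ccccc1
Why: Standard silylation of a primary allylic alcohol; the diphenylsilyl ether is chosen because it must outlast the acetal hydrolyses of steps 4 and 16.

Step 4
Reactants: 5 (5S)-5-{3-[(tert-butyldiphenylsilyl)oxy]prop-1-en-2-yl}-7,7-dimethoxyheptan-2-one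
Product: 6 (3S)-3-{3-[(tert-butyldiphenylsilyl)oxy]prop-1-en-2-yl}-6-oxoheptanal (fragment A)
Conditions: TsOH·H2O (cat.), acetone/H2O, rt
Reagents that add atoms: water, O
Why: Acid-catalysed acetal hydrolysis; the acyclic dimethyl acetal is far more labile than the silyl ether, and short contact at room temperature avoids the intramolecular aldol reaction of the 1,6-keto aldehyde.

Step 5
Reactants: 7 nerol
Product: 8 neryl acetate
Conditions: Ac2O, pyridine, DMAP (cat.), CH2Cl2, 0 °C to rt
Reagents that add atoms: acetic anhydride, CC(=O)OC(C)=O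
Why: Acetylation; the allylic acetoxy group deactivates the adjacent alkene toward ozone in step 6.

Step 6
Reactants: 8 neryl acetate
Product: 10 (2Z)-6,6-dimethoxy-3-methylhex-2-en-1-yl acetate, via aldehyde 9 (not isolated)
Conditions: O3 (1 equiv), CH2Cl2/MeOH, −78 °C; TsOH·H2O, rt; NaHCO3, then Me2S, rt
Reagents that add atoms: methanol, CO
Why: Regioselective ozonolysis: the distal trisubstituted alkene is more electron-rich than the one bearing the allylic acetoxy group and is cleaved first, aldehyde 9 is acetalised in the same flask and Me2S reduces the acetone-derived hydroperoxide; the Z alkene is untouched.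

Step 7
Reactants: 10 (2Z)-6,6-dimethoxy-3-methylhex-2-en-1-yl acetate
Product: 11 (2Z)-6,6-dimethoxy-3-methylhex-2-en-1-ol
Conditions: K2CO3 (cat.), MeOH, 0 °C to rt
Reagents that add atoms: none
Why: Base-catalysed transesterification of the acetate with methanol; the acetal is stable to base.

Step 8
Reactants: 11 (2Z)-6,6-dimethoxy-3-methylhex-2-en-1-ol
Product: 13 (2Z)-1-bromo-6,6-dimethoxy-3-methylhex-2-ene, via allylic mesylate 12 (not isolated)
Conditions: MsCl, Et3N, THF, −40 °C; LiBr, THF, −40 to 0 °C
Reagents that add atoms: lithium bromide, [Li+].[Br-]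
Why: Mesylation and SN2 displacement by bromide at low temperature; no acid is released, so the allylic system does not ionise and both the Z geometry and the acetal survive.

Step 9
Reactants: 13 (2Z)-1-bromo-6,6-dimethoxy-3-methylhex-2-ene; 14 propyne
Product: 16 (5Z)-9,9-dimethoxy-6-methylnon-5-en-2-yne, via propynylmagnesium bromide 15 (not isolated)
Conditions: 14, EtMgBr, THF, 0 °C to rt; then CuI (cat.), 13, THF, 0 °C to rt
Reagents that add atoms: none
Why: Copper-catalysed coupling of an alkynyl Grignard reagent with a primary allylic bromide, SN2 at the unhindered CH2 and not SN2′ at the fully substituted γ-carbon; it forms C10–C11 and keeps the Z alkene.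

Step 10
Reactants: 16 (5Z)-9,9-dimethoxy-6-methylnon-5-en-2-yne
Product: 18 (2E,5Z)-2-iodo-9,9-dimethoxy-6-methylnona-2,5-diene (fragment B), via alkenylzirconocene chloride 17 (not isolated)
Conditions: Cp2Zr(H)Cl (excess), THF, rt to 45 °C; then I2, THF, 0 °C
Reagents that add atoms: iodine, II
Why: Hydrozirconation–iodination: syn addition of Zr–H, with excess reagent equilibrating the regioisomers toward zirconium on the less hindered methyl-bearing carbon (C12), and iodinolysis with retention gives the E alkenyl iodide; the trisubstituted alkene and the acetal do not react with Cp2Zr(H)Cl.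

Step 11
Reactants: 6 (3S)-3-{3-[(tert-butyldiphenylsilyl)oxy]prop-1-en-2-yl}-6-oxoheptanal; 18 (2E,5Z)-2-iodo-9,9-dimethoxy-6-methylnona-2,5-diene
Product: 19 (5S,8E,11Z)-5-{3-[(tert-butyldiphenylsilyl)oxy]prop-1-en-2-yl}-7-hydroxy-15,15-dimethoxy-8,12-dimethylpentadeca-8,11-dien-2-one (both C7 epimers; C7 is C13 of the target)
Conditions: CrCl2, NiCl2 (cat.), DMSO, rt
Reagents that add atoms: none
Why: Nozaki–Hiyama–Kishi reaction: oxidative addition of the alkenyl iodide to zerovalent nickel formed from NiCl2, transmetalation to trivalent chromium and addition of the alkenylchromium to the aldehyde, not to the methyl ketone; C12–C13 forms with retention of the E geometry, and the uncontrolled C13 centre is removed in step 12.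

Step 12
Reactants: 19 (5S,8E,11Z)-5-{3-[(tert-butyldiphenylsilyl)oxy]prop-1-en-2-yl}-7-hydroxy-15,15-dimethoxy-8,12-dimethylpentadeca-8,11-dien-2-one
Product: 20 (5S,8E,11Z)-5-{3-[(tert-butyldiphenylsilyl)oxy]prop-1-en-2-yl}-15,15-dimethoxy-8,12-dimethylpentadeca-8,11-diene-2,7-dione
Conditions: Dess–Martin periodinane, pyridine, CH2Cl2, 0 °C to rt
Reagents that add atoms: none
Why: Dess–Martin oxidation of the allylic alcohol; the pyridine buffer protects the acetal from the acetic acid released and is too weak a base to move the C8 alkene into conjugation through the doubly allylic C10 methylene.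

Step 13
Reactants: 20 (5S,8E,11Z)-5-{3-[(tert-butyldiphenylsilyl)oxy]prop-1-en-2-yl}-15,15-dimethoxy-8,12-dimethylpentadeca-8,11-diene-2,7-dione
Product: 21 (5S,8E,11Z)-5-{3-[(tert-butyldiphenylsilyl)oxy]prop-1-en-2-yl}-2,2,15,15-tetramethoxy-8,12-dimethylpentadeca-8,11-dien-7-one
Conditions: HC(OMe)3, MeOH, PPTS (cat.), rt
Reagents that add atoms: trimethyl orthoformate, COC(OC)OC; methanol, CO
Why: Chemoselective ketalisation: the saturated methyl ketone forms its dimethyl ketal under mild acid while the conjugated, α-branched enone does not, which masks C4 for the reduction in step 14.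

Step 14
Reactants: 21 (5S,8E,11Z)-5-{3-[(tert-butyldiphenylsilyl)oxy]prop-1-en-2-yl}-2,2,15,15-tetramethoxy-8,12-dimethylpentadeca-8,11-dien-7-one
Product: 22 (5S,7R,8E,11Z)-5-{3-[(tert-butyldiphenylsilyl)oxy]prop-1-en-2-yl}-2,2,15,15-tetramethoxy-8,12-dimethylpentadeca-8,11-dien-7-ol
Conditions: (S)-Me-CBS oxazaborolidine, catecholborane, toluene, −78 °C
Reagents that add atoms: none
Why: Corey–Bakshi–Shibata reduction: the oxazaborolidine binds the ketone oxygen anti to the larger α-methylalkenyl group and hydride from coordinated catecholborane adds to one face, the (S) catalyst giving the R carbinol (C13); catecholborane at −78 °C neither hydroborates the alkenes nor attacks the acetals.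

Step 15
Reactants: 22 (5S,7R,8E,11Z)-5-{3-[(tert-butyldiphenylsilyl)oxy]prop-1-en-2-yl}-2,2,15,15-tetramethoxy-8,12-dimethylpentadeca-8,11-dien-7-ol
Product: 23 (5S,7R,8E,11Z)-5-{3-[(tert-butyldiphenylsilyl)oxy]prop-1-en-2-yl}-2,2,15,15-tetramethoxy-8,12-dimethylpentadeca-8,11-dien-7-yl acetate
Conditions: Ac2O, pyridine, DMAP (cat.), CH2Cl2, 0 °C
Reagents that add atoms: acetic anhydride, CC(=O)OC(C)=O
Why: Acetylation of the only free hydroxyl with retention at C13; placing the acetate here means O13 never has to be distinguished from O5 later.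

Step 16
Reactants: 23 (5S,7R,8E,11Z)-5-{3-[(tert-butyldiphenylsilyl)oxy]prop-1-en-2-yl}-2,2,15,15-tetramethoxy-8,12-dimethylpentadeca-8,11-dien-7-yl acetate
Product: 24 (5S,7R,8E,11Z)-5-{3-[(tert-butyldiphenylsilyl)oxy]prop-1-en-2-yl}-8,12-dimethyl-2,15-dioxopentadeca-8,11-dien-7-yl acetate (C4 ketone, C5 aldehyde)
Conditions: PPTS, acetone/H2O, rt to 40 °C
Reagents that add atoms: water, O
Why: Mild acid-catalysed hydrolysis of the two acyclic acetals (ketal at C4, acetal at C5); at this acidity the allylic acetate does not ionise and the silyl ether stays on.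

Step 17
Reactants: 24 (5S,7R,8E,11Z)-5-{3-[(tert-butyldiphenylsilyl)oxy]prop-1-en-2-yl}-8,12-dimethyl-2,15-dioxopentadeca-8,11-dien-7-yl acetate
Product: 26 (1S,4S,13R,8Z,11E)-13-acetoxy-16-[(tert-butyldiphenylsilyl)oxy]cembra-8,11,15(17)-triene-4,5-diol (both C5 epimers), via titanium diolate 25 (not isolated)
Conditions: TiCl3(DME)1.5, Zn–Cu, DME, reflux; then 24 by syringe pump over about 30 h at 25 °C (high dilution); aq. K2CO3
Reagents that add atoms: none
Why: Titanium-induced pinacol coupling: low-valent titanium on the Zn–Cu surface transfers an electron first to the more easily reduced C5 aldehyde, and the titanium-bound ketyl adds to the C4 ketone held on the same or a neighbouring titanium centre, giving the titanium 4,5-diolate 25; at 25 °C the reaction stops there, because deoxygenation to the alkene needs reflux, and aqueous K2CO3 frees the diol. The closest known reaction type is the titanium-mediated pinacol macrocyclisation of open-chain keto aldehydes to 14-membered carbocyclic 1,2-diols. The one ring that closes is the 14-membered carbocycle, by end-to-end union of the chain termini C4 and C5 under slow addition and high dilution, with the oxophilic metal as the template that gathers both carbonyls. C4 is set by the face of the ketone that meets C5; the only control is the fold of the tethered chain, shaped by the Z and E alkenes and by the C1 and C13 substituents. C5 also forms here, but rings of this size tend toward the trans diol while the target is cis, so its configuration is not relied on and is reset in steps 18 and 19. The selectivity the step must have is chemoselectivity for the two carbonyl groups: the alkenes, the silyl ether and the acetate are not expected to be reduced by this reagent at 25 °C, and no other carbonyl pair is present.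

Step 18
Reactants: 26 (1S,4S,13R,8Z,11E)-13-acetoxy-16-[(tert-butyldiphenylsilyl)oxy]cembra-8,11,15(17)-triene-4,5-diol (both C5 epimers)
Product: 27 (1S,4S,13R,8Z,11E)-13-acetoxy-16-[(tert-butyldiphenylsilyl)oxy]-4-hydroxycembra-8,11,15(17)-trien-5-one
Conditions: SO3·pyridine, DMSO, iPr2NEt, CH2Cl2, 0 °C to rt
Reagents that add atoms: none
Why: Parikh–Doering oxidation: only the secondary C5 carbinol can be oxidised, so both C5 epimers converge on one ketol; activated DMSO does not cleave glycols, and the tertiary hydroxyl, acetate and silyl ether are inert.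

Step 19
Reactants: 27 (1S,4S,13R,8Z,11E)-13-acetoxy-16-[(tert-butyldiphenylsilyl)oxy]-4-hydroxycembra-8,11,15(17)-trien-5-one
Product: 28 (1S,4S,5R,13R,8Z,11E)-13-acetoxy-16-[(tert-butyldiphenylsilyl)oxy]cembra-8,11,15(17)-triene-4,5-diol
Conditions: Zn(BH4)2, Et2O, −30 to 0 °C; aq. NH4Cl
Reagents that add atoms: none
Why: Chelation-controlled reduction: zinc bridges the C4 hydroxyl and the C5 carbonyl oxygen in a five-membered chelate and hydride adds to C5 from the chelate face carrying the C4 methyl, not the ring methylene C3, which is also the outer face of the macrocycle; this gives the erythro, ring-cis 5R carbinol, and the acetate is not reduced at this temperature.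

Step 20
Reactants: 28 (1S,4S,5R,13R,8Z,11E)-13-acetoxy-16-[(tert-butyldiphenylsilyl)oxy]cembra-8,11,15(17)-triene-4,5-diol
Product: 29 (1S,4S,5R,13R,8Z,11E)-13-acetoxycembra-8,11,15(17)-triene-4,5,16-triol
Conditions: TBAF, AcOH (1:1), THF, 0 °C to rt
Reagents that add atoms: none
Why: Fluoride-mediated desilylation, buffered with acetic acid so that the acetate neither migrates nor is cleaved.

Step 21
Reactants: 29 (1S,4S,5R,13R,8Z,11E)-13-acetoxycembra-8,11,15(17)-triene-4,5,16-triol
Product: 30 (1S,4S,5R,13R,8Z,11E)-13-acetoxy-4,5-dihydroxycembra-8,11,15(17)-trien-16-al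
Conditions: Cu(MeCN)4OTf (cat.), 2,2′-bipyridine, TEMPO, N-methylimidazole, air, MeCN, rt
Reagents that add atoms: none
Why: Copper/nitroxyl aerobic oxidation, selective for the unhindered primary allylic alcohol over the secondary and tertiary hydroxyls; it is chosen over MnO2, which can cleave 1,2-diols.

Step 22
Reactants: 30 (1S,4S,5R,13R,8Z,11E)-13-acetoxy-4,5-dihydroxycembra-8,11,15(17)-trien-16-al
Product: 31 (1S,4S,5R,13R,8Z,11E)-13-acetoxy-4,5-dihydroxycembra-8,11,15(17)-trien-16-oic acid
Conditions: NaClO2, NaH2PO4, 2-methyl-2-butene, t-BuOH/H2O, 0 °C to rt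
Reagents that add atoms: sodium chlorite, [Na+].[O-]Cl=O
Why: Pinnick oxidation of the 2-substituted acrolein to the acrylic acid; 2-methyl-2-butene traps the hypochlorous acid so that the trisubstituted alkenes are not chlorinated.

Step 23
Reactants: 31 (1S,4S,5R,13R,8Z,11E)-13-acetoxy-4,5-dihydroxycembra-8,11,15(17)-trien-16-oic acid
Product: 33 (1S,4S,5R,13R,8Z,11E)-13-acetoxy-5-hydroxycembra-8,11,15(17)-trien-16,4-olide (target), via mixed anhydride 32 (not isolated)
Conditions: 2-methyl-6-nitrobenzoic anhydride, DMAP, Et3N, CH2Cl2, slow addition of 31 (high dilution), rt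
Reagents that add atoms: none
Why: Shiina lactonisation: the carboxylate forms mixed anhydride 32 with the hindered aroyl group and DMAP passes the acryloyl unit to the tertiary O4, closing the seven-membered lactone; seven-membered closure is intrinsically faster than the eight-membered closure onto O5 and is helped by the quaternary C4, and an O5 acyl isomer, if formed, can reach the same lactone by 1,2-acyl shift; no stereocentre is touched.

## Compound list

1 | (S)-(−)-limonene, (4S)-1-methyl-4-(prop-1-en-2-yl)cyclohex-1-ene | CC1=CC[C@H](CC1)C(C)=C | starting material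
2 | (3S)-6-hydroperoxy-6-methoxy-3-(prop-1-en-2-yl)heptanal (C6 epimers) | COC(C)(OO)CC[C@@H](CC=O)C(C)=C | intermediate (not isolated)
3 | (5S)-7,7-dimethoxy-5-(prop-1-en-2-yl)heptan-2-one | CC(=O)CC[C@@H](CC(OC)OC)C(C)=C | intermediate
4 | (5S)-5-(3-hydroxyprop-1-en-2-yl)-7,7-dimethoxyheptan-2-one | CC(=O)CC[C@@H](CC(OC)OC)C(=C)CO | intermediate
5 | (5S)-5-{3-[(tert-butyldiphenylsilyl)oxy]prop-1-en-2-yl}-7,7-dimethoxyheptan-2-one | CC(=O)CC[C@@H](CC(OC)OC)C(=C)CO[Si](c1ccccc1)(c1ccccc1)C(C)(C)C | intermediate
6 | (3S)-3-{3-[(tert-butyldiphenylsilyl)oxy]prop-1-en-2-yl}-6-oxoheptanal (fragment A) | CC(=O)CC[C@@H](CC=O)C(=C)CO[Si](c1ccccc1)(c1ccccc1)C(C)(C)C | intermediate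
7 | nerol, (2Z)-3,7-dimethylocta-2,6-dien-1-ol | CC(C)=CCC/C(C)=C\CO | starting material
8 | neryl acetate, (2Z)-3,7-dimethylocta-2,6-dien-1-yl acetate | CC(C)=CCC/C(C)=C\COC(C)=O | intermediate
9 | (2Z)-3-methyl-6-oxohex-2-en-1-yl acetate | O=CCC/C(C)=C\COC(C)=O | intermediate (not isolated)
10 | (2Z)-6,6-dimethoxy-3-methylhex-2-en-1-yl acetate | COC(OC)CC/C(C)=C\COC(C)=O | intermediate
11 | (2Z)-6,6-dimethoxy-3-methylhex-2-en-1-ol | COC(OC)CC/C(C)=C\CO | intermediate
12 | (2Z)-6,6-dimethoxy-3-methylhex-2-en-1-yl methanesulfonate | COC(OC)CC/C(C)=C\COS(C)(=O)=O | intermediate (not isolated)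
13 | (2Z)-1-bromo-6,6-dimethoxy-3-methylhex-2-ene | COC(OC)CC/C(C)=C\CBr | intermediate
14 | propyne | CC#C | starting material
15 | prop-1-yn-1-ylmagnesium bromide | CC#C[Mg]Br | intermediate (not isolated)
16 | (5Z)-9,9-dimethoxy-6-methylnon-5-en-2-yne | CC#CC/C=C(/C)CCC(OC)OC | intermediate
17 | chlorobis(cyclopentadienyl)[(2E,5Z)-9,9-dimethoxy-6-methylnona-2,5-dien-2-yl]zirconium | C/C(=C\C/C=C(/C)CCC(OC)OC)[Zr](Cl)(C1C=CC=C1)C1C=CC=C1 | intermediate (not isolated)
18 | (2E,5Z)-2-iodo-9,9-dimethoxy-6-methylnona-2,5-diene (fragment B) | I/C(C)=C/C/C=C(/C)CCC(OC)OC | intermediate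
19 | (5S,8E,11Z)-5-{3-[(tert-butyldiphenylsilyl)oxy]prop-1-en-2-yl}-7-hydroxy-15,15-dimethoxy-8,12-dimethylpentadeca-8,11-dien-2-one (C7 epimers) | CC(=O)CC[C@@H](CC(O)/C(C)=C/C/C=C(/C)CCC(OC)OC)C(=C)CO[Si](c1ccccc1)(c1ccccc1)C(C)(C)C | intermediate
20 | (5S,8E,11Z)-5-{3-[(tert-butyldiphenylsilyl)oxy]prop-1-en-2-yl}-15,15-dimethoxy-8,12-dimethylpentadeca-8,11-diene-2,7-dione | CC(=O)CC[C@@H](CC(=O)/C(C)=C/C/C=C(/C)CCC(OC)OC)C(=C)CO[Si](c1ccccc1)(c1ccccc1)C(C)(C)C | intermediate
21 | (5S,8E,11Z)-5-{3-[(tert-butyldiphenylsilyl)oxy]prop-1-en-2-yl}-2,2,15,15-tetramethoxy-8,12-dimethylpentadeca-8,11-dien-7-one | COC(C)(OC)CC[C@@H](CC(=O)/C(C)=C/C/C=C(/C)CCC(OC)OC)C(=C)CO[Si](c1ccccc1)(c1ccccc1)C(C)(C)C | intermediate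
22 | (5S,7R,8E,11Z)-5-{3-[(tert-butyldiphenylsilyl)oxy]prop-1-en-2-yl}-2,2,15,15-tetramethoxy-8,12-dimethylpentadeca-8,11-dien-7-ol | COC(C)(OC)CC[C@@H](C[C@@H](O)/C(C)=C/C/C=C(/C)CCC(OC)OC)C(=C)CO[Si](c1ccccc1)(c1ccccc1)C(C)(C)C | intermediate
23 | (5S,7R,8E,11Z)-5-{3-[(tert-butyldiphenylsilyl)oxy]prop-1-en-2-yl}-2,2,15,15-tetramethoxy-8,12-dimethylpentadeca-8,11-dien-7-yl acetate | COC(C)(OC)CC[C@@H](C[C@@H](OC(C)=O)/C(C)=C/C/C=C(/C)CCC(OC)OC)C(=C)CO[Si](c1ccccc1)(c1ccccc1)C(C)(C)C | intermediate
24 | (5S,7R,8E,11Z)-5-{3-[(tert-butyldiphenylsilyl)oxy]prop-1-en-2-yl}-8,12-dimethyl-2,15-dioxopentadeca-8,11-dien-7-yl acetate (open-chain C4 ketone C5 aldehyde) | CC(=O)CC[C@@H](C[C@@H](OC(C)=O)/C(C)=C/C/C=C(/C)CCC=O)C(=C)CO[Si](c1ccccc1)(c1ccccc1)C(C)(C)C | intermediate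
25 | dichlorotitanium 4,5-diolate of 26 | C=C(CO[Si](c1ccccc1)(c1ccccc1)C(C)(C)C)[C@H]1CC[C@]2(C)O[Ti](Cl)(Cl)OC2CC/C(C)=C\C/C=C(C)/[C@H](OC(C)=O)C1 | intermediate (not isolated)
26 | (1S,4S,13R,8Z,11E)-13-acetoxy-16-[(tert-butyldiphenylsilyl)oxy]cembra-8,11,15(17)-triene-4,5-diol (C5 epimers) | C=C(CO[Si](c1ccccc1)(c1ccccc1)C(C)(C)C)[C@H]1CC[C@](C)(O)C(O)CC/C(C)=C\C/C=C(C)/[C@H](OC(C)=O)C1 | intermediate
27 | (1S,4S,13R,8Z,11E)-13-acetoxy-16-[(tert-butyldiphenylsilyl)oxy]-4-hydroxycembra-8,11,15(17)-trien-5-one | C=C(CO[Si](c1ccccc1)(c1ccccc1)C(C)(C)C)[C@H]1CC[C@](C)(O)C(=O)CC/C(C)=C\C/C=C(C)/[C@H](OC(C)=O)C1 | intermediate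
28 | (1S,4S,5R,13R,8Z,11E)-13-acetoxy-16-[(tert-butyldiphenylsilyl)oxy]cembra-8,11,15(17)-triene-4,5-diol | C=C(CO[Si](c1ccccc1)(c1ccccc1)C(C)(C)C)[C@H]1CC[C@](C)(O)[C@H](O)CC/C(C)=C\C/C=C(C)/[C@H](OC(C)=O)C1 | intermediate
29 | (1S,4S,5R,13R,8Z,11E)-13-acetoxycembra-8,11,15(17)-triene-4,5,16-triol | C=C(CO)[C@H]1CC[C@](C)(O)[C@H](O)CC/C(C)=C\C/C=C(C)/[C@H](OC(C)=O)C1 | intermediate
30 | (1S,4S,5R,13R,8Z,11E)-13-acetoxy-4,5-dihydroxycembra-8,11,15(17)-trien-16-al | C=C(C=O)[C@H]1CC[C@](C)(O)[C@H](O)CC/C(C)=C\C/C=C(C)/[C@H](OC(C)=O)C1 | intermediate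
31 | (1S,4S,5R,13R,8Z,11E)-13-acetoxy-4,5-dihydroxycembra-8,11,15(17)-trien-16-oic acid | C=C(C(=O)O)[C@H]1CC[C@](C)(O)[C@H](O)CC/C(C)=C\C/C=C(C)/[C@H](OC(C)=O)C1 | intermediate
32 | mixed anhydride of 31 with 2-methyl-6-nitrobenzoic acid | C=C(C(=O)OC(=O)c1c(C)cccc1[N+](=O)[O-])[C@H]1CC[C@](C)(O)[C@H](O)CC/C(C)=C\C/C=C(C)/[C@H](OC(C)=O)C1 | intermediate (not isolated)
33 | (1S,4S,5R,13R,8Z,11E)-13-acetoxy-5-hydroxycembra-8,11,15(17)-trien-16,4-olide (CNP0344673.1) | C=C1C(=O)O[C@@]2(C)CC[C@H]1C[C@@H](OC(C)=O)/C(C)=C/C/C=C(/C)CC[C@H]2O | target

## Step count and least certain steps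

Total: 23 steps. Longest linear sequence: 19 steps (nerol 7 to target 33, steps 5–23). The limonene branch (steps 1–4) joins at step 11.

**Step 17 (key step).** The most likely failure is poor facial selectivity at the C4 ketone, because the only biasing elements (the C1 branch, the C13 acetate, the two alkene geometries) act remotely through chain folding. A second concern is ionisation of the allylic acetate by the Lewis-acidic titanium chlorides. The fallback replaces kinetic control in a single pass by separation and oxidative recycling. It sets out from 24, whose cyclisation would deliver the 4R diols F1 beside 26. F1 is separated and cleaved with Pb(OAc)4 in CH2Cl2 at 0 °C (glycol cleavage, the reverse of the pinacol), and the route is rejoined at 24 for another pass.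

**Step 23.** The likely failure is acylation of the secondary O5 (eight-membered lactone or intermolecular esters) competing with the slow acylation of the tertiary O4. The fallback enforces regiochemistry by protection. It sets out from enal 30, which is silylated at O5 (TESCl, imidazole, DMF) to the triethylsilyl ether enal F2. Pinnick oxidation gives the silyloxy acid F3, lactonisation under the conditions of step 23 gives the silylated lactone F4, and HF·pyridine in THF removes the silyl group to rejoin the route at 33.

**Step 19.** The likely failure is loss of facial control if the zinc chelate is not the reacting species in the macrocycle or if the ring fold exposes the other face, which would give the trans diol. The fallback replaces substrate control by reagent control. It sets out from 27, whose tertiary hydroxyl is silylated with N-(trimethylsilyl)imidazole to the trimethylsilyl ether ketone F5. Reduction with (S)-Me-CBS oxazaborolidine and catecholborane, where the quaternary carbon acts as the large group, gives the 5R silyloxy alcohol F6. PPTS in MeOH at 0 °C removes the trimethylsilyl group and rejoins the route at 28.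

**Step 2.** The likely failures are over-oxidation to the enal, competing oxidation at the C1 methine and incomplete conversion, all typical of selenium dioxide on isopropenyl groups. The fallback replaces direct hydroxylation by ene-type chlorination and substitution. It sets out from 3, which with NaOCl and CeCl3·7H2O in CH2Cl2/H2O at 0 °C gives the allylic chloride F7. KOAc in DMF converts this into the allylic acetate F8, and K2CO3 in MeOH rejoins the route at 4.

**Step 14.** The likely failure is insufficient face discrimination, because the "small" group of the enone is a β-branched chain and not a methyl group. The fallback sets the centre by invertive substitution and not by reduction. It sets out from 21, whose reduction would give the 13S alcohol F9 beside 22. F9 is separated and treated with AcOH, PPh3 and DIAD (Mitsunobu reaction), which forms the acetate with inversion and rejoins the route at 23.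

## Further compounds

F1 | step 17 | (1S,4R,13R,8Z,11E)-13-acetoxy-16-[(tert-butyldiphenylsilyl)oxy]cembra-8,11,15(17)-triene-4,5-diol (C5 epimers) | C=C(CO[Si](c1ccccc1)(c1ccccc1)C(C)(C)C)[C@H]1CC[C@@](C)(O)C(O)CC/C(C)=C\C/C=C(C)/[C@H](OC(C)=O)C1
F2 | step 23 | (1S,4S,5R,13R,8Z,11E)-13-acetoxy-4-hydroxy-5-[(triethylsilyl)oxy]cembra-8,11,15(17)-trien-16-al | C=C(C=O)[C@H]1CC[C@](C)(O)[C@H](O[Si](CC)(CC)CC)CC/C(C)=C\C/C=C(C)/[C@H](OC(C)=O)C1
F3 | step 23 | (1S,4S,5R,13R,8Z,11E)-13-acetoxy-4-hydroxy-5-[(triethylsilyl)oxy]cembra-8,11,15(17)-trien-16-oic acid | C=C(C(=O)O)[C@H]1CC[C@](C)(O)[C@H](O[Si](CC)(CC)CC)CC/C(C)=C\C/C=C(C)/[C@H](OC(C)=O)C1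
F4 | step 23 | (1S,4S,5R,13R,8Z,11E)-13-acetoxy-5-[(triethylsilyl)oxy]cembra-8,11,15(17)-trien-16,4-olide | C=C1C(=O)O[C@@]2(C)CC[C@H]1C[C@@H](OC(C)=O)/C(C)=C/C/C=C(/C)CC[C@H]2O[Si](CC)(CC)CC
F5 | step 19 | (1S,4S,13R,8Z,11E)-13-acetoxy-16-[(tert-butyldiphenylsilyl)oxy]-4-[(trimethylsilyl)oxy]cembra-8,11,15(17)-trien-5-one | C=C(CO[Si](c1ccccc1)(c1ccccc1)C(C)(C)C)[C@H]1CC[C@](C)(O[Si](C)(C)C)C(=O)CC/C(C)=C\C/C=C(C)/[C@H](OC(C)=O)C1
F6 | step 19 | (1S,4S,5R,13R,8Z,11E)-13-acetoxy-16-[(tert-butyldiphenylsilyl)oxy]-4-[(trimethylsilyl)oxy]cembra-8,11,15(17)-trien-5-ol | C=C(CO[Si](c1ccccc1)(c1ccccc1)C(C)(C)C)[C@H]1CC[C@](C)(O[Si](C)(C)C)[C@H](O)CC/C(C)=C\C/C=C(C)/[C@H](OC(C)=O)C1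
F7 | step 2 | (5S)-5-(3-chloroprop-1-en-2-yl)-7,7-dimethoxyheptan-2-one | CC(=O)CC[C@@H](CC(OC)OC)C(=C)CCl
F8 | step 2 | 2-[(3S)-1,1-dimethoxy-6-oxoheptan-3-yl]prop-2-en-1-yl acetate | CC(=O)CC[C@@H](CC(OC)OC)C(=C)COC(C)=O
F9 | step 14 | (5S,7S,8E,11Z)-5-{3-[(tert-butyldiphenylsilyl)oxy]prop-1-en-2-yl}-2,2,15,15-tetramethoxy-8,12-dimethylpentadeca-8,11-dien-7-ol | COC(C)(OC)CC[C@@H](C[C@H](O)/C(C)=C/C/C=C(/C)CCC(OC)OC)C(=C)CO[Si](c1ccccc1)(c1ccccc1)C(C)(C)C
A1 | alternative 1 | open-chain (8Z,11E)-dienol with free C13 hydroxyl, C4 dioxolane, C5 1,3-dioxane and C16 tert-butyldimethylsilyl ether | O[C@H](C[C@H](CCC1(C)OCCO1)C(=C)CO[Si](C)(C)C(C)(C)C)/C(C)=C/C/C=C(/C)CCC2OCCCO2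
A2 | alternative 1 | C10–C13 vinyl oxirane of the limonene-derived half (C13 configured as in A1, C12 either epimer) | C=CC1(C)O[C@@H]1C[C@H](CCC2(C)OCCO2)C(=C)CO[Si](C)(C)C(C)(C)C
A3 | alternative 1 | 2-(1,3-dioxan-2-yl)ethylmagnesium bromide | Br[Mg]CCC1OCCCO1
A4 | alternative 1 | (Z)-[4-(1,3-dioxan-2-yl)-2-methylbut-1-en-1-yl]copper | [Cu]/C=C(/C)CCC1OCCCO1
A5 | alternative 2 | bis-silyl ether of the deacetyl target (C13 triethylsilyl, C5 tert-butyldimethylsilyl) | C=C1C(=O)O[C@@]2(C)CC[C@H]1C[C@@H](O[Si](CC)(CC)CC)/C(C)=C/C/C=C(/C)CC[C@H]2O[Si](C)(C)C(C)(C)C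
A6 | alternative 2 | macrocyclic C15 alkenyl iodide with free C4 hydroxyl, C5 tert-butyldimethylsilyl ether and C13 triethylsilyl ether | C=C(I)[C@H]1CC[C@](C)(O)[C@H](O[Si](C)(C)C(C)(C)C)CC/C(C)=C\C/C=C(C)/[C@H](O[Si](CC)(CC)CC)C1
A7 | alternative 3 | bicyclic C13 enone lactone, C5 tert-butyldimethylsilyl ether | C=C1C(=O)O[C@@]2(C)CC[C@H]1CC(=O)/C(C)=C/C/C=C(/C)CC[C@H]2O[Si](C)(C)C(C)(C)C
A8 | alternative 3 | seven-membered lactone carrying the C14 primary iodide and the C12 alkenyl iodide | C=C1C(=O)O[C@@](C)(CC[C@H]1CI)[C@H](O[Si](C)(C)C(C)(C)C)CC/C(C)=C\C/C=C(C)/I
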